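**Retrosynthetic overview**

1. Target 26 ⇒ acyclic epoxy aldehyde / (Z)-β-iodo enoate 22 in one flask: C6–C7 closes the ten-membered carbocycle, O6 acylates C12 (butenolide), then E1cB opening of the 4,5-epoxide and transannular C4–O → C1 hemiketalisation build the oxygen bridge (the glaucolide → hirsutinolide relationship).
2. Ring order: carbocycle, then lactone, then oxolane bridge. C4 comes from a Sharpless epoxide, C1 follows from C4, and the C6 centre is destroyed.
3. 22 ⇒ ynoate 16 (MgI2/CH2O halo-aldol installs C7–I and C13) ⇒ aldehyde 14 + methyl propiolate (C8 by Zn-ProPhenol alkynylation).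
4. 14 ⇒ 2,3-dione 8 + thioacetate silyl ketene acetal (C10 by Cu-box Mukaiyama aldol); 8 ⇒ geraniol (C1–C6, C15) + ethyl vinyl ether (C10, C14).

Assumption: germacrane numbering is used (C1 hemiketal carbon, C4 ether carbon, C5=C6 enol-lactone olefin, C7=C11 butenolide olefin, C8 carbinol, C10 acetoxy carbon, C12 lactone carbonyl, C13 CH2OAc), and each chiral catalyst is taken to follow its published sense of induction (the antipodal ligand is used if it does not). TBDPS = tert-butyldiphenylsilyl.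

**Route**

Step 1
Reactants: 1 geraniol
Product: 2 geranyl TBDPS ether
Conditions: TBDPSCl, imidazole, DMF, rt
Reagents that add atoms: tert-butyl(chloro)diphenylsilane, CC(C)(C)[Si](Cl)(c1ccccc1)c1ccccc1
Why: Imidazole-promoted silyl ether formation masks the primary allylic alcohol (C6–OH) for the organolithium and acid steps; no stereocentre is involved.

Step 2
Reactants: 2 geranyl TBDPS ether
Product: 4 (4E)-6-[(tert-butyldiphenylsilyl)oxy]-4-methylhex-4-enal, via 6,7-epoxide 3 (not isolated)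
Conditions: mCPBA, CH2Cl2, −20 °C; then H5IO6, THF/Et2O, 0 °C
Reagents that add atoms: mCPBA, OOC(=O)c1cccc(Cl)c1
Why: Peracid epoxidation selects the electron-rich, unhindered distal olefin over the allyl silyl ether olefin, and periodic acid cleaves the epoxide through its diol (one-pot epoxidation/oxidative cleavage) to the aldehyde that becomes C1.

Step 3
Reactants: 4 (4E)-6-[(tert-butyldiphenylsilyl)oxy]-4-methylhex-4-enal; 5 ethyl vinyl ether
Product: 7 (6E)-8-[(tert-butyldiphenylsilyl)oxy]-3-hydroxy-6-methyloct-6-en-2-one (racemic), via enol ether adduct 6 (not isolated)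
Conditions: 5, t-BuLi, THF, −78 to 0 °C; then 4, −78 °C; then 0.5 M HCl, THF, 0 °C
Reagents that add atoms: water, O
Why: 1-Ethoxyvinyllithium is an acetyl anion equivalent whose 1,2-addition and enol ether hydrolysis give the acyloin and bring in C10 and C14; the carbinol centre is removed in step 4.

Step 4
Reactants: 7 (6E)-8-[(tert-butyldiphenylsilyl)oxy]-3-hydroxy-6-methyloct-6-en-2-one
Product: 8 (6E)-8-[(tert-butyldiphenylsilyl)oxy]-6-methyloct-6-ene-2,3-dione
Conditions: IBX, EtOAc, 75 °C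
Reagents that add atoms: none
Why: IBX oxidation of the α-ketol gives the vicinal diketone without touching the olefin or the silyl ether.

Step 5
Reactants: 9 S-ethyl ethanethioate
Product: 10 {[1-(ethylsulfanyl)ethenyl]oxy}trimethylsilane
Conditions: LiN(iPr)2, TMSCl, THF, −78 °C
Reagents that add atoms: chlorotrimethylsilane, C[Si](C)(C)Cl
Why: Kinetic O-silylation of the thioester lithium enolate gives the silyl ketene thioacetal needed for the Mukaiyama aldol.

Step 6
Reactants: 8 (6E)-8-[(tert-butyldiphenylsilyl)oxy]-6-methyloct-6-ene-2,3-dione; 10 {[1-(ethylsulfanyl)ethenyl]oxy}trimethylsilane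
Product: 12 S-ethyl (3S,7E)-9-[(tert-butyldiphenylsilyl)oxy]-3-hydroxy-3,7-dimethyl-4-oxonon-7-enethioate, via TMS ether 11 (not isolated)
Conditions: [Cu((S,S)-t-Bu-box)](OTf)2 (10 mol%), THF, −78 °C; then 1 M HCl
Reagents that add atoms: none
Why: In this Evans Cu-box Mukaiyama aldol the diketone chelates divalent copper through both carbonyls and the silyl ketene thioacetal attacks the less hindered acetyl carbonyl (C10) on the face left open by the tert-butyl groups, as with pyruvate esters, which sets C10 as S.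

Step 7
Reactants: 12 S-ethyl (3S,7E)-9-[(tert-butyldiphenylsilyl)oxy]-3-hydroxy-3,7-dimethyl-4-oxonon-7-enethioate
Product: 13 S-ethyl (3S,7E)-3-acetoxy-9-[(tert-butyldiphenylsilyl)oxy]-3,7-dimethyl-4-oxonon-7-enethioate
Conditions: Ac2O, TMSOTf (2 mol%), CH2Cl2, −40 °C
Reagents that add atoms: acetic anhydride, CC(=O)OC(C)=O
Why: TMSOTf-catalysed acylation acetylates the hindered tertiary α-ketol under non-basic conditions that avoid retro-aldol cleavage and β-elimination.

Step 8
Reactants: 13 S-ethyl (3S,7E)-3-acetoxy-9-[(tert-butyldiphenylsilyl)oxy]-3,7-dimethyl-4-oxonon-7-enethioate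
Product: 14 (3S,7E)-9-[(tert-butyldiphenylsilyl)oxy]-3,7-dimethyl-1,4-dioxonon-7-en-3-yl acetate
Conditions: Et3SiH, Pd/C (10%), acetone, rt
Reagents that add atoms: none
Why: Fukuyama reduction (Pd-catalysed hydrosilane reduction of a thioester) gives the C8 aldehyde in the presence of the ketone, the acetate and the trisubstituted olefin.

Step 9
Reactants: 14 (3S,7E)-9-[(tert-butyldiphenylsilyl)oxy]-3,7-dimethyl-1,4-dioxonon-7-en-3-yl acetate; 15 methyl propiolate
Product: 16 methyl (4R,6S,10E)-6-acetoxy-12-[(tert-butyldiphenylsilyl)oxy]-4-hydroxy-6,10-dimethyl-7-oxododec-10-en-2-ynoate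
Conditions: Me2Zn, (S,S)-ProPhenol (20 mol%), Ph3PO, toluene, 4 °C
Reagents that add atoms: none
Why: Trost dinuclear-zinc ProPhenol alkynylation adds the zinc alkynylide of methyl propiolate to the aldehyde only (the ketone is untouched) under ligand control, which sets C8 as R.

Step 10
Reactants: 16 methyl (4R,6S,10E)-6-acetoxy-12-[(tert-butyldiphenylsilyl)oxy]-4-hydroxy-6,10-dimethyl-7-oxododec-10-en-2-ynoate; 17 formaldehyde
Product: 18 methyl (2Z,4R,6S,10E)-6-acetoxy-12-[(tert-butyldiphenylsilyl)oxy]-4-hydroxy-2-(hydroxymethyl)-3-iodo-6,10-dimethyl-7-oxododeca-2,10-dienoate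
Conditions: MgI2, CH2O (from paraformaldehyde), CH2Cl2, −40 to 0 °C
Reagents that add atoms: magnesium iodide, [Mg+2].[I-].[I-]
Why: Proposed new method: MgI2 adds iodide to C7 of the ynoate to give a magnesium β-iodo allenolate that is hydroxymethylated at C11 by formaldehyde held on the C8 magnesium alkoxide, so that C13 enters on the C8 side and the (2Z) isomer (iodine cis to CO2Me) results, while any (2E) isomer lactonises onto C8–OH and is removed; the closest known reaction is the MgI2-promoted halo-aldol (β-iodo Morita–Baylis–Hillman) reaction of propiolates and ynones with aldehydes.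

Step 11
Reactants: 18 methyl (2Z,4R,6S,10E)-6-acetoxy-12-[(tert-butyldiphenylsilyl)oxy]-4-hydroxy-2-(hydroxymethyl)-3-iodo-6,10-dimethyl-7-oxododeca-2,10-dienoate
Product: 19 methyl (2Z,4R,6S,10E)-6-acetoxy-2-(acetoxymethyl)-12-[(tert-butyldiphenylsilyl)oxy]-4-hydroxy-3-iodo-6,10-dimethyl-7-oxododeca-2,10-dienoate
Conditions: Ac2O (1.1 equiv), 2,4,6-collidine, CH2Cl2, −20 °C
Reagents that add atoms: acetic anhydride, CC(=O)OC(C)=O
Why: Low-temperature acylation with a hindered base acetylates the primary allylic C13–OH and leaves the hindered secondary C8–OH free (selective acylation).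

Step 12
Reactants: 19 methyl (2Z,4R,6S,10E)-6-acetoxy-2-(acetoxymethyl)-12-[(tert-butyldiphenylsilyl)oxy]-4-hydroxy-3-iodo-6,10-dimethyl-7-oxododeca-2,10-dienoate
Product: 20 methyl (2Z,4R,6S,10E)-6-acetoxy-2-(acetoxymethyl)-4,12-dihydroxy-3-iodo-6,10-dimethyl-7-oxododeca-2,10-dienoate
Conditions: HF·pyridine, THF/pyridine, 0 °C to rt
Reagents that add atoms: none
Why: Fluoride desilylation frees the C6 allylic alcohol while the acetates, the methyl ester and the vinyl iodide survive.

Step 13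
Reactants: 20 methyl (2Z,4R,6S,10E)-6-acetoxy-2-(acetoxymethyl)-4,12-dihydroxy-3-iodo-6,10-dimethyl-7-oxododeca-2,10-dienoate
Product: 21 methyl (2Z,4R,6S)-6-acetoxy-2-(acetoxymethyl)-4-hydroxy-9-[(2R,3R)-3-(hydroxymethyl)-2-methyloxiran-2-yl]-3-iodo-6-methyl-7-oxonon-2-enoate
Conditions: Ti(OiPr)4, D-(−)-DIPT, t-BuOOH, 4 Å MS, CH2Cl2, −20 °C
Reagents that add atoms: tert-butyl hydroperoxide, CC(C)(C)OO
Why: Sharpless asymmetric epoxidation of the (E)-trisubstituted primary allylic alcohol with the D-tartrate gives the (2R,3R)-epoxy alcohol (geraniol with the L-tartrate gives 2S,3S), which sets C4 as R, and the electron-poor iodo enoate olefin is inert.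

Step 14
Reactants: 21 methyl (2Z,4R,6S)-6-acetoxy-2-(acetoxymethyl)-4-hydroxy-9-[(2R,3R)-3-(hydroxymethyl)-2-methyloxiran-2-yl]-3-iodo-6-methyl-7-oxonon-2-enoate
Product: 22 methyl (2Z,4R,6S)-6-acetoxy-2-(acetoxymethyl)-9-[(2R,3S)-3-formyl-2-methyloxiran-2-yl]-4-hydroxy-3-iodo-6-methyl-7-oxonon-2-enoate
Conditions: TEMPO (10 mol%), PhI(OAc)2, CH2Cl2, rt
Reagents that add atoms: none
Why: Oxoammonium (TEMPO) oxidation is selective for the primary alcohol over the hindered secondary C8–OH and gives the epoxy aldehyde without opening the epoxide.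

Step 15
Reactants: 22 methyl (2Z,4R,6S)-6-acetoxy-2-(acetoxymethyl)-9-[(2R,3S)-3-formyl-2-methyloxiran-2-yl]-4-hydroxy-3-iodo-6-methyl-7-oxonon-2-enoate
Product: 26 target (1S,4R,5E,8R,10S)-10,13-diacetoxy-1,4-epoxy-1,8-dihydroxygermacra-5,7(11)-dien-12,6-olide, via NHK carbinol 23 (not isolated), via epoxy keto macrolide 24 (not isolated), via 4-hydroxy enol lactone 25 (not isolated)
Conditions: CrCl2, NiCl2 (cat.), THF/DMSO, 2 mM, rt; then Et3N, rt
Reagents that add atoms: none
Why: Nozaki–Hiyama–Kishi addition of the alkenylchromium (retention of olefin geometry) to the aldehyde closes the ten-membered ring at C6–C7, the chromium alkoxide acylates the cis CO2Me to the butenolide, and Et3N with Lewis-acidic trivalent chromium then enolises C6–H so that E1cB opening of the 4,5-epoxide and transannular addition of the C4 alkoxide to the C1 ketone follow as in the known conversion of glaucolides into hirsutinolides, with both C6 epimers converging, the ring forcing the 5E olefin and C4 fixing C1 because only the cis-bridged hemiketal can span the ring.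

**Compound list**

1 | geraniol, (2E)-3,7-dimethylocta-2,6-dien-1-ol | CC(C)=CCC/C(C)=C/CO | starting material
2 | geranyl TBDPS ether, tert-butyl{[(2E)-3,7-dimethylocta-2,6-dien-1-yl]oxy}diphenylsilane | CC(C)=CCC/C(C)=C/CO[Si](c1ccccc1)(c1ccccc1)C(C)(C)C | intermediate
3 | 6,7-epoxide of 2 (racemic), tert-butyl{[(2E)-5-(3,3-dimethyloxiran-2-yl)-3-methylpent-2-en-1-yl]oxy}diphenylsilane | CC1(C)OC1CC/C(C)=C/CO[Si](c1ccccc1)(c1ccccc1)C(C)(C)C | intermediate (not isolated)
4 | (4E)-6-[(tert-butyldiphenylsilyl)oxy]-4-methylhex-4-enal | O=CCC/C(C)=C/CO[Si](c1ccccc1)(c1ccccc1)C(C)(C)C | intermediate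
5 | ethyl vinyl ether | C=COCC | starting material
6 | (6E)-8-[(tert-butyldiphenylsilyl)oxy]-2-ethoxy-6-methylocta-1,6-dien-3-ol (racemic) | C=C(OCC)C(O)CC/C(C)=C/CO[Si](c1ccccc1)(c1ccccc1)C(C)(C)C | intermediate (not isolated)
7 | (6E)-8-[(tert-butyldiphenylsilyl)oxy]-3-hydroxy-6-methyloct-6-en-2-one (racemic) | CC(=O)C(O)CC/C(C)=C/CO[Si](c1ccccc1)(c1ccccc1)C(C)(C)C | intermediate
8 | (6E)-8-[(tert-butyldiphenylsilyl)oxy]-6-methyloct-6-ene-2,3-dione | CC(=O)C(=O)CC/C(C)=C/CO[Si](c1ccccc1)(c1ccccc1)C(C)(C)C | intermediate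
9 | S-ethyl ethanethioate | CCSC(C)=O | starting material
10 | {[1-(ethylsulfanyl)ethenyl]oxy}trimethylsilane | C=C(O[Si](C)(C)C)SCC | intermediate
11 | S-ethyl (3S,7E)-9-[(tert-butyldiphenylsilyl)oxy]-3,7-dimethyl-4-oxo-3-[(trimethylsilyl)oxy]non-7-enethioate | CCSC(=O)C[C@](C)(O[Si](C)(C)C)C(=O)CC/C(C)=C/CO[Si](c1ccccc1)(c1ccccc1)C(C)(C)C | intermediate (not isolated)
12 | S-ethyl (3S,7E)-9-[(tert-butyldiphenylsilyl)oxy]-3-hydroxy-3,7-dimethyl-4-oxonon-7-enethioate | CCSC(=O)C[C@](C)(O)C(=O)CC/C(C)=C/CO[Si](c1ccccc1)(c1ccccc1)C(C)(C)C | intermediate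
13 | S-ethyl (3S,7E)-3-acetoxy-9-[(tert-butyldiphenylsilyl)oxy]-3,7-dimethyl-4-oxonon-7-enethioate | CCSC(=O)C[C@](C)(OC(C)=O)C(=O)CC/C(C)=C/CO[Si](c1ccccc1)(c1ccccc1)C(C)(C)C | intermediate
14 | (3S,7E)-9-[(tert-butyldiphenylsilyl)oxy]-3,7-dimethyl-1,4-dioxonon-7-en-3-yl acetate | O=CC[C@](C)(OC(C)=O)C(=O)CC/C(C)=C/CO[Si](c1ccccc1)(c1ccccc1)C(C)(C)C | intermediate
15 | methyl propiolate | C#CC(=O)OC | starting material
16 | methyl (4R,6S,10E)-6-acetoxy-12-[(tert-butyldiphenylsilyl)oxy]-4-hydroxy-6,10-dimethyl-7-oxododec-10-en-2-ynoate | COC(=O)C#C[C@H](O)C[C@](C)(OC(C)=O)C(=O)CC/C(C)=C/CO[Si](c1ccccc1)(c1ccccc1)C(C)(C)C | intermediate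
17 | formaldehyde (from paraformaldehyde) | C=O | starting material
18 | methyl (2Z,4R,6S,10E)-6-acetoxy-12-[(tert-butyldiphenylsilyl)oxy]-4-hydroxy-2-(hydroxymethyl)-3-iodo-6,10-dimethyl-7-oxododeca-2,10-dienoate | COC(=O)/C(CO)=C(\I)[C@H](O)C[C@](C)(OC(C)=O)C(=O)CC/C(C)=C/CO[Si](c1ccccc1)(c1ccccc1)C(C)(C)C | intermediate
19 | methyl (2Z,4R,6S,10E)-6-acetoxy-2-(acetoxymethyl)-12-[(tert-butyldiphenylsilyl)oxy]-4-hydroxy-3-iodo-6,10-dimethyl-7-oxododeca-2,10-dienoate | COC(=O)/C(COC(C)=O)=C(\I)[C@H](O)C[C@](C)(OC(C)=O)C(=O)CC/C(C)=C/CO[Si](c1ccccc1)(c1ccccc1)C(C)(C)C | intermediate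
20 | methyl (2Z,4R,6S,10E)-6-acetoxy-2-(acetoxymethyl)-4,12-dihydroxy-3-iodo-6,10-dimethyl-7-oxododeca-2,10-dienoate | COC(=O)/C(COC(C)=O)=C(\I)[C@H](O)C[C@](C)(OC(C)=O)C(=O)CC/C(C)=C/CO | intermediate
21 | methyl (2Z,4R,6S)-6-acetoxy-2-(acetoxymethyl)-4-hydroxy-9-[(2R,3R)-3-(hydroxymethyl)-2-methyloxiran-2-yl]-3-iodo-6-methyl-7-oxonon-2-enoate | COC(=O)/C(COC(C)=O)=C(\I)[C@H](O)C[C@](C)(OC(C)=O)C(=O)CC[C@@]1(C)O[C@@H]1CO | intermediate
22 | methyl (2Z,4R,6S)-6-acetoxy-2-(acetoxymethyl)-9-[(2R,3S)-3-formyl-2-methyloxiran-2-yl]-4-hydroxy-3-iodo-6-methyl-7-oxonon-2-enoate | COC(=O)/C(COC(C)=O)=C(\I)[C@H](O)C[C@](C)(OC(C)=O)C(=O)CC[C@@]1(C)O[C@@H]1C=O | intermediate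
23 | NHK carbinol, methyl (4R,5R,8R,10S)-10,13-diacetoxy-4,5-epoxy-6,8-dihydroxy-1-oxogermacr-7(11)-en-12-oate with CO2Me cis to C6 (both C6 epimers) | COC(=O)/C(COC(C)=O)=C(\C1O)[C@H](O)C[C@](C)(OC(C)=O)C(=O)CC[C@@]2(C)O[C@@H]21 | intermediate (not isolated)
24 | epoxy keto macrolide, (4R,5R,8R,10S)-10,13-diacetoxy-4,5-epoxy-8-hydroxy-1-oxogermacr-7(11)-en-12,6-olide (both C6 epimers) | CC(=O)OCC1=C2[C@H](O)C[C@](C)(OC(C)=O)C(=O)CC[C@@]3(C)O[C@@H]3C2OC1=O | intermediate (not isolated)
25 | 4-hydroxy enol lactone, (4R,5E,8R,10S)-10,13-diacetoxy-4,8-dihydroxy-1-oxogermacra-5,7(11)-dien-12,6-olide | CC(=O)OCC1=C2/C(=C\[C@@](O)(C)CCC(=O)[C@@](C)(OC(C)=O)C[C@H]2O)OC1=O | intermediate (not isolated)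
26 | (1S,4R,5E,8R,10S)-10,13-diacetoxy-1,4-epoxy-1,8-dihydroxygermacra-5,7(11)-dien-12,6-olide (CNP0203479.1) | CC(=O)OCC1=C2/C(=C\[C@@]3(C)CC[C@](O)(O3)[C@@](C)(OC(C)=O)C[C@H]2O)OC1=O | target

**Step count and risks**

Total step count: 15 (14 in the main chain plus the one-step preparation of 10). Longest linear sequence: 14 steps from geraniol (steps 1–4 and 6–15).

Steps most likely to fail:

Step 15 (one-flask ring closure, lactonisation and bridging). The tetrasubstituted alkenylchromium has to close a ten-membered ring onto a fragile epoxy aldehyde. If this fails, ring closure is moved ahead of epoxidation. Setting out from 20, MnO2 oxidises the allylic alcohol to the enal F1. CrCl2/NiCl2 then closes the ring on this more robust aldehyde and lactonises to the 4,5-ene macrolide F2, whose C6 epimers are separated. The epimer whose lactone oxygen lies on the alkene face that must receive the epoxide oxygen is epoxidised with mCPBA (outer-face attack as in parthenolide-type germacrolides; the Shi ketone with KHSO5 if reagent control is needed). This comes back to the route at 24, now as an isolated compound, which Et3N or silica gel converts into 26. The cost is that C4 is then relayed from C6 and at most one C6 epimer is usable.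

Step 10 (halo-aldol). The geometry of the tetrasubstituted iodo enoate rests on delivery of formaldehyde from the C8 alkoxide. If the (2E) isomer dominates, C13 is delivered through a temporary silicon tether instead. Setting out from 16, (bromomethyl)chlorodimethylsilane and imidazole give the bromomethylsilyl ether F3. LiI in THF adds iodide to the ynoate and the allenolate is alkylated intramolecularly by the tethered CH2Br, which gives the cyclic siloxane F4 with C13 necessarily cis to C8. Tamao oxidation (H2O2, KF, KHCO3) then cleaves the C–Si bond and comes back to the route at 18.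

Step 9 (alkynylation of the β-acetoxy aldehyde). Risks are β-elimination of acetate, 1,3-acetyl shift to the new C8 alkoxide and modest ligand control with an α-unbranched aldehyde. If they prevail, C8 is set by reduction instead of addition. Setting out from 14, lithium methyl propiolate (LiN(SiMe3)2, THF, −78 °C, quenched cold) gives the epimeric carbinol F5. Dess–Martin periodinane gives the ynone F6. Noyori transfer hydrogenation with RuCl[(R,R)-TsDPEN](p-cymene) in i-PrOH reduces only the ynone and comes back to the route at 16.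

Further compounds
F1 | step 15 | enal, methyl (2Z,4R,6S,10E)-6-acetoxy-2-(acetoxymethyl)-4-hydroxy-3-iodo-6,10-dimethyl-7,12-dioxododeca-2,10-dienoate | COC(=O)/C(COC(C)=O)=C(\I)[C@H](O)C[C@](C)(OC(C)=O)C(=O)CC/C(C)=C/C=O
F2 | step 15 | 4,5-ene macrolide, (4E,8R,10S)-10,13-diacetoxy-8-hydroxy-1-oxogermacra-4,7(11)-dien-12,6-olide (C6 epimers) | CC(=O)OCC1=C2[C@H](O)C[C@](C)(OC(C)=O)C(=O)CC/C(C)=C/C2OC1=O
F3 | step 10 | bromomethylsilyl ether, 4-O-[(bromomethyl)dimethylsilyl] derivative of 16 | COC(=O)C#C[C@H](O[Si](C)(C)CBr)C[C@](C)(OC(C)=O)C(=O)CC/C(C)=C/CO[Si](c1ccccc1)(c1ccccc1)C(C)(C)C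
F4 | step 10 | cyclic siloxane, methyl (6R)-5-iodo-2,2-dimethyl-3,6-dihydro-2H-1,2-oxasiline-4-carboxylate carrying at C6 the (2S,6E)-2-acetoxy-8-[(tert-butyldiphenylsilyl)oxy]-2,6-dimethyl-3-oxooct-6-en-1-yl chain | COC(=O)C1=C(I)[C@@H](C[C@](C)(OC(C)=O)C(=O)CC/C(C)=C/CO[Si](c2ccccc2)(c2ccccc2)C(C)(C)C)O[Si](C)(C)C1
F5 | step 9 | epimeric carbinol, methyl (6S,10E)-6-acetoxy-12-[(tert-butyldiphenylsilyl)oxy]-4-hydroxy-6,10-dimethyl-7-oxododec-10-en-2-ynoate (C4 epimer mixture) | COC(=O)C#CC(O)C[C@](C)(OC(C)=O)C(=O)CC/C(C)=C/CO[Si](c1ccccc1)(c1ccccc1)C(C)(C)C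
F6 | step 9 | ynone, methyl (6S,10E)-6-acetoxy-12-[(tert-butyldiphenylsilyl)oxy]-6,10-dimethyl-4,7-dioxododec-10-en-2-ynoate | COC(=O)C#CC(=O)C[C@](C)(OC(C)=O)C(=O)CC/C(C)=C/CO[Si](c1ccccc1)(c1ccccc1)C(C)(C)C
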